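Charging 2.50 mM of reagent against 5.0 mM of starting material, with 100 µM of free catalyst, is a decision about how many times the catalyst may go round.

starting material 5.0 mM; reagent 2.50 mM; free catalyst 100 µM; time 10 min

    catalyst intermediate D ⇌ free catalyst + target (K1 = 9.0 × 10⁻⁴ M, k1 = 53.0 s⁻¹)
    catalyst intermediate B → catalyst intermediate C (k2 = 1.22 s⁻¹)
    catalyst intermediate C ⇌ by-product + catalyst intermediate D (K3 = 0.00114 M, k3 = 5.51 s⁻¹)
    reagent + catalyst intermediate A → catalyst intermediate B (k4 = 2750 M⁻¹ s⁻¹)
    starting material + free catalyst ⇌ catalyst intermediate A (K5 = 507 M⁻¹, k5 = 95000 M⁻¹ s⁻¹)

- the reaction counts as stopped when no species that holds the starting material changes by six tenths of a point or more over the second half of the time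
- run time (flask): 10 min

* why nothing more happens at 10 min, or that something still does (forward and back rates have come level / it is still moving / the reagent has run out first / no working catalyst is left / all of the starting material has reacted)
* share of the starting material used up at 10 min
* target at 10 min, in percent of the starting material charged
* amount of target if the flask were left three thousand times as long, in percent of the starting material charged

Each round takes in one starting material and one reagent, and gives out one target and one by-product. The quantity to count is therefore the turn budget, the reagent charge over the catalyst charge: 25.0 rounds. Using up the starting material needs 50.0 rounds, more than the budget. So in my reckoning the reagent runs short, and target heads for about half of the charge.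

A fresh round takes about 1.15 s, and the passage from intermediate B to intermediate C takes longer than the other steps counted. At that pace, in my reckoning, target starts as a straight line of 5.22 mM min⁻¹, and at that slope the budget lasts 0.479 min.

The line then bends. Near the knee, [target], [by-product] and [starting material] each stand near 2.50 mM. Counting free catalyst as 1, intermediate A weighs 1.27, intermediate D 2.78 and intermediate C 6.09, so intermediate C is the resting state. Intermediate A is then 11.4 % of the catalyst, and the reagent decays with a half-life of 0.369 min, far shorter than the 10 min run. Counted from the full charge at that half-life, the reagent reckons down to 1.75 × 10⁻⁵ µM over the run, so in my reckoning the reagent runs out first and the curve lies flat.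

Intermediate B loses its feed along with the reagent, so in my reckoning the level falls short of the budget by what intermediates C and D hold. By this reckoning target comes to 48.4 %, and it stays at 48.4 % on long standing. Counting intermediate A as well, conversion comes to 50.2 %.

The forecast says the reagent has run out first, with conversion 50.2 %, target 48.4 % and 48.4 % on long standing. It places the shortfall in material that “stays bound on the catalyst”.

In the simulation, the reagent has run out first, with conversion 50.2 %, target 48.4 % and 48.4 % on long standing.

Target in this flask counts 24.2 finished rounds of the budget of 25.0. The slowest mode of this flask has a half-life of 0.357 min at 10.0 min, far shorter than the run, and at the end the reagent stands at 0 % of its charge against 50 % of the charged starting material. The flask with 20 mM of starting material has the same budget but needs 200 rounds, which gives 12.5 % of its charge. Simulated, its target reaches 12.3 % at 10.0 min, with 87 % of its starting material still there, unbound.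

The constants used here were drawn at random within sensible limits, and the outcome is calculated.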